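The target does not stay as made: it passes reversibly into the isomer of the product, and the question is what share of the pair remains target after 2.5 h as the second substrate is varied.

| setting | alpha | eta | larch | birch | maple | oak |
|---|---|---|---|---|---|---|
| starting material | 0.30 M | 0.30 M | 0.30 M | 0.30 M | 0.30 M | 0.30 M |
| second substrate | 0.096 M | 0.66 M | 0.0800 M | 0.150 M | 0.300 M | 0.600 M |
| precatalyst | 0.30 mM | 0.30 mM | 0.30 mM | 0.30 mM | 0.30 mM | 0.30 mM |
| remark | run made earlier | run made earlier |  |  |  |  |
| time |  |  | 2.5 h | 2.5 h | 2.5 h | 2.5 h |

| run | time / min | target / % | isomer of the product / % | starting material / % |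
|---|---|---|---|---|
| alpha | 6.00 | 0 | 0 | 89.0 |
| alpha | 10.0 | 0.4 | 0.3 | 82.6 |
| alpha | 15.0 | 1.0 | 0.1 | 72.9 |
| alpha | 20.0 | 2.9 | 0.9 | 65.9 |
| alpha | 30.0 | 8.6 | 1.8 | 50.2 |
| alpha | 50.0 | 19.0 | 4.6 | 27.0 |
| alpha | 80.0 | 29.8 | 9.8 | 12.7 |
| eta | 4.00 | 0 | 0.2 | 92.3 |
| eta | 12.0 | 0.1 | 0.9 | 79.4 |
| eta | 20.0 | 0.7 | 0 | 69.6 |
| eta | 30.0 | 1.4 | 0.6 | 58.3 |
| eta | 50.0 | 9.5 | 2.4 | 35.3 |
| eta | 60.0 | 15.1 | 2.7 | 25.6 |
| eta | 80.0 | 24.9 | 7.0 | 14.1 |

(scatter of a reading: 0.5 percentage points)

- the analysis behind the earlier runs scatters by 0.5 percentage points, standard deviation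
- reactions considered so far: catalyst intermediate A -> free catalyst + target; starting material <-> dormant form; target <-> isomer of the product; starting material + free catalyst <-> catalyst intermediate A; second substrate + free catalyst <-> catalyst intermediate B; catalyst intermediate B -> free catalyst + second product; precatalyst -> free catalyst
- "hardly changes" means that all values lie within two and a half points (for a concentration: within two and a half percent of the largest)

* share of target in all that became target or isomer of the product for larch, birch, maple, oak, in this order
* the shape of the row from first to last (falls, then rises / falls all the way / rises, then falls / hardly changes / rises all the way)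

In alpha we read two things from the late readings. The ratio of isomer to target at 80.0 min is a reading of where the pair is heading, and the isomer's gain since 50.0 min, per unit of mean target, is a rate. The slope ignores the way back, so we treat the rate as a low estimate.

R = c(isomer)/c(target) = 0.329

k = 0.00710 min⁻¹

τ = 1/(k(1 + 1/R)) = 34.8 min

N = t/τ = 4.31

N, the relaxation number, is the asked time counted in relaxation times of the pair. At large N the pair is under thermodynamic control, and the share is 1/(1 + R), here read as 75.3%.

Is one number enough? At 80.0 min eta reads 78.1%, higher than the 75.3% of alpha. Eta, with more second substrate than oak, shows 1.4% target at 30.0 min. Counting from then, N is still 3.44, so we estimate a spread of about 0.46 percentage points. Our reckoning is a flat row near 75.3%.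

The forecast differs: it gives 50.5%, 51.5%, 53.5%, 57%, so that the row rises all the way, on the ground that “A later start gives target less time to isomerise”.

The flasks give 75.7%, 75.7%, 75.8%, 75.8%: the row hardly changes.

    catalyst intermediate A → free catalyst + target (k = 145 min⁻¹)
    starting material ⇌ dormant form (K = 3.00, k = 0.0197 min⁻¹)
    target ⇌ isomer of the product (K = 0.330, k = 0.0429 min⁻¹)
    starting material + free catalyst ⇌ catalyst intermediate A (K = 9.30 M⁻¹, k = 237 M⁻¹ min⁻¹)
    second substrate + free catalyst ⇌ catalyst intermediate B (K = 140 M⁻¹, k = 14700 M⁻¹ min⁻¹)
    catalyst intermediate B → free catalyst + second product (k = 362 min⁻¹)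
    precatalyst → free catalyst (k = 0.0107 min⁻¹)

In larch, the half-life of target by the forward step alone is 0.27 h at 2.50 h, shorter than the 2.5 h of the run. With this rate and R, N becomes 26.0, larger than our 4.31. Oak, the flask with the most second substrate of the four, holds 39.7% target and 12.7% isomer at 2.50 h, a share of 75.8%, and at 25.0 h, where our N reaches 43.1, it holds 75.1% target and 24.8% isomer.

The data come from a simulation from invented constants; noise was put on by code.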